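The C7–C8–C9 unit of the target, a 2-aryloxy-1,3-diol with ring A on C7 and the ring B oxygen on C8, is treated as a reduced cis-3-aryloxy-4-aryloxetan-2-one, whose cis geometry corresponds to the threo (7S,8S) pair. One catalytic asymmetric ketene–aldehyde (2+2) cycloaddition forms the C7–C8 bond and the O7–C9 acyl bond, closes the four-membered lactone and sets both stereocentres. Its precursors are an aryloxyacetyl chloride carrying ring B and O-pivaloylvanillin; both phenols travel as pivalates, so that a single hydride step afterwards opens the lactone and unmasks them.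

Key step: step 6

Labels: C7 is the benzylic carbinol carbon on ring A (4-hydroxy-3-methoxyphenyl), C8 the carbon bearing the oxygen of ring B (4-hydroxy-2,6-dimethoxyphenyl), C9 the CH2OH carbon, and O7 the oxygen on C7.

Assumption: the absolute sense of step 6 is assigned by analogy with alkylketene-derived ammonium enolates, on which basis the quinine-derived catalyst is expected to lead to the (2S,3R)-lactone; should the antipode form, the pseudoenantiomeric O-trimethylsilylquinidine replaces it directly.

Design note: the ring B oxygen is protected as a pivalate, not as an ether, so no hydrogenolysis is needed on a molecule that holds a p-hydroxybenzylic alcohol. Benzyl is used only as the ester of the acetate unit and is removed before the key step.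

Step 1
Reactants: 1 vanillin
Product: 2 4-formyl-2-methoxyphenyl pivalate
Conditions: PivCl, Et3N, 4-(dimethylamino)pyridine (cat.), CH2Cl2, 0 °C → rt
Reagents that add atoms: pivaloyl chloride, CC(C)(C)C(=O)Cl
Why: O-acylation of the only nucleophilic site, the phenol, under amine base and nucleophilic catalysis should give the hindered aryl ester and leave the aldehyde untouched.

Step 2
Reactants: 3 2,6-dimethoxy-1,4-benzoquinone
Product: 5 4-hydroxy-3,5-dimethoxyphenyl pivalate, via 2,6-dimethoxyhydroquinone 4 (not isolated)
Conditions: H2 (1 atm), 10% Pd/C, THF, rt; filter under Ar; then PivCl (1.0 equiv), pyridine, −20 → 0 °C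
Reagents that add atoms: pivaloyl chloride, CC(C)(C)C(=O)Cl
Why: Catalytic hydrogenation reduces the quinone to the hydroquinone, and the bulky acyl chloride should then esterify the unhindered C4 hydroxyl in preference to the C1 hydroxyl flanked by two methoxy groups (sterically controlled chemoselective O-acylation).

Step 3
Reactants: 5 4-hydroxy-3,5-dimethoxyphenyl pivalate; 6 benzyl bromoacetate
Product: 7 benzyl 2-[2,6-dimethoxy-4-(pivaloyloxy)phenoxy]acetate
Conditions: K2CO3, acetone, reflux
Reagents that add atoms: none
Why: Williamson etherification, in which the phenoxide of 5 displaces bromide from the activated α-bromo ester by SN2, should proceed under dry carbonate conditions that cleave neither the aryl pivalate nor the benzyl ester.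

Step 4
Reactants: 7 benzyl 2-[2,6-dimethoxy-4-(pivaloyloxy)phenoxy]acetate
Product: 8 2-[2,6-dimethoxy-4-(pivaloyloxy)phenoxy]acetic acid
Conditions: H2 (1 atm), 10% Pd/C, EtOAc, rt
Reagents that add atoms: none
Why: Hydrogenolysis of the benzyl ester C–O bond should release the acid under neutral conditions that leave the aryl pivalate and the aryl alkyl ethers intact.

Step 5
Reactants: 8 2-[2,6-dimethoxy-4-(pivaloyloxy)phenoxy]acetic acid
Product: 9 2-[2,6-dimethoxy-4-(pivaloyloxy)phenoxy]acetyl chloride
Conditions: (COCl)2, DMF (cat.), CH2Cl2, 0 °C → rt; concentrate and use directly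
Reagents that add atoms: oxalyl chloride, O=C(Cl)C(=O)Cl
Why: Acid chloride formation through the chloroiminium species from oxalyl chloride and catalytic DMF gives only gaseous by-products, and both ring positions ortho to the ether oxygen are blocked, so no intramolecular acylation can compete.

Step 6
Reactants: 9 2-[2,6-dimethoxy-4-(pivaloyloxy)phenoxy]acetyl chloride; 2 4-formyl-2-methoxyphenyl pivalate
Product: 11 4-{(2S,3R)-3-[2,6-dimethoxy-4-(pivaloyloxy)phenoxy]-4-oxooxetan-2-yl}-2-methoxyphenyl pivalate, via aryloxyketene 10 (not isolated)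
Conditions: O-trimethylsilylquinine (15 mol%), LiClO4 (2 equiv), i-Pr2NEt (2.5 equiv), CH2Cl2/Et2O, −78 °C, 9 added slowly to 2 (1.5 equiv)
Reagents that add atoms: none
Why: Proposed new method: i-Pr2NEt dehydrochlorinates 9 to ketene 10, the quinuclidine nitrogen of the alkaloid adds to its carbonyl carbon from the side of the hydrogen to give a (Z)-ammonium enolate (aryloxy group cis to the enolate oxygen), and this enolate adds to lithium-bound aldehyde 2 through a closed six-membered chair to form C7–C8 as the syn aldolate. The lithium alkoxide O7 then attacks the acylammonium carbon C9 in a 4-exo-trig acyl substitution, which closes the oxetan-2-one (O7–C9 bond) and returns the catalyst. The closest known reaction type is the cinchona alkaloid and lithium salt co-catalysed acyl halide–aldehyde cyclocondensation of alkylketenes, which gives cis-3,4-disubstituted β-lactones; a heteroatom-substituted (aryloxy) ketene is the untested element, although aryloxyketenes are known to form the same kind of ammonium enolate in alkaloid-catalysed β-lactam synthesis. C8 is set by the enolate face that the quinine skeleton leaves open, and C7 is set relative to C8 by the equatorial aryl group of 2 in the chair, so that aryl and aryloxy end up cis. The step needs cis over trans selectivity, one enolate face and cross-addition ahead of ketene dimerization: the fixed (Z)-enolate geometry, slow addition of 9 into an excess of 2, and the pivalate of 2 (a more electrophilic carbonyl and a lactone less prone to benzylic C7–O ionization than an ether-protected one) are meant to secure these.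

Step 7
Reactants: 11 4-{(2S,3R)-3-[2,6-dimethoxy-4-(pivaloyloxy)phenoxy]-4-oxooxetan-2-yl}-2-methoxyphenyl pivalate
Product: 12 (1S,2S)-1-(4-hydroxy-3-methoxyphenyl)-2-(4-hydroxy-2,6-dimethoxyphenoxy)propane-1,3-diol
Conditions: LiAlH4 (excess), THF, −78 → 0 °C (11 added to the hydride); aq. KNaC4H4O6/NH4Cl work-up under Ar
Reagents that add atoms: none
Why: Hydride reduction should attack the strained lactone carbonyl first and open it by acyl C9–O7 cleavage to the C9 carbinol, which leaves the C7–O and C8–O bonds and both stereocentres untouched, and on warming should reduce the two aryl pivalates to the free phenols.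

Compound list
1 | vanillin (4-hydroxy-3-methoxybenzaldehyde) | COc1cc(C=O)ccc1O | starting material
2 | 4-formyl-2-methoxyphenyl pivalate (O-pivaloylvanillin) | COc1cc(C=O)ccc1OC(=O)C(C)(C)C | intermediate
3 | 2,6-dimethoxy-1,4-benzoquinone | COC1=CC(=O)C=C(OC)C1=O | starting material
4 | 2,6-dimethoxybenzene-1,4-diol (2,6-dimethoxyhydroquinone; not isolated) | COc1cc(O)cc(OC)c1O | intermediate
5 | 4-hydroxy-3,5-dimethoxyphenyl pivalate | COc1cc(OC(=O)C(C)(C)C)cc(OC)c1O | intermediate
6 | benzyl bromoacetate | O=C(CBr)OCc1ccccc1 | starting material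
7 | benzyl 2-[2,6-dimethoxy-4-(pivaloyloxy)phenoxy]acetate | COc1cc(OC(=O)C(C)(C)C)cc(OC)c1OCC(=O)OCc1ccccc1 | intermediate
8 | 2-[2,6-dimethoxy-4-(pivaloyloxy)phenoxy]acetic acid | COc1cc(OC(=O)C(C)(C)C)cc(OC)c1OCC(=O)O | intermediate
9 | 2-[2,6-dimethoxy-4-(pivaloyloxy)phenoxy]acetyl chloride | COc1cc(OC(=O)C(C)(C)C)cc(OC)c1OCC(=O)Cl | intermediate
10 | [2,6-dimethoxy-4-(pivaloyloxy)phenoxy]ketene (not isolated) | COc1cc(OC(=O)C(C)(C)C)cc(OC)c1OC=C=O | intermediate
11 | 4-{(2S,3R)-3-[2,6-dimethoxy-4-(pivaloyloxy)phenoxy]-4-oxooxetan-2-yl}-2-methoxyphenyl pivalate (cis lactone) | COc1cc([C@H](O3)[C@H](C3=O)Oc2c(OC)cc(OC(=O)C(C)(C)C)cc2OC)ccc1OC(=O)C(C)(C)C | intermediate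
12 | (1S,2S)-1-(4-hydroxy-3-methoxyphenyl)-2-(4-hydroxy-2,6-dimethoxyphenoxy)propane-1,3-diol (threo, 7S,8S) | COc1cc([C@H](O)[C@H](CO)Oc2c(OC)cc(O)cc2OC)ccc1O | target

Total step count: 7. Longest linear sequence: 6 steps (steps 2 to 7, from quinone 3).

Steps most likely to fail

Step 6 (bears the label). The ammonium enolate may be consumed by further ketene instead of by the aldehyde. Lithium chelation by the 2,6-dimethoxyaryloxy group may loosen the chair and erode cis or facial selectivity. The acidic C8–H of the lactone may also epimerize under the amine base. The fallback uses known auxiliary chemistry; it sets out from acid chloride 9 and aldehyde 2 and comes back to the route at target 12. Acid chloride 9 acylates the lithium salt of (R)-4-benzyloxazolidin-2-one (n-BuLi, THF, −78 °C) to give (R)-4-benzyl-3-{2-[2,6-dimethoxy-4-(pivaloyloxy)phenoxy]acetyl}oxazolidin-2-one F1. Its (Z)-boron enolate (n-Bu2BOTf, i-Pr2NEt, CH2Cl2, −78 → 0 °C) is combined with 2 in an Evans syn-aldol addition. This should give (R)-4-benzyl-3-{(2R,3S)-2-[2,6-dimethoxy-4-(pivaloyloxy)phenoxy]-3-hydroxy-3-[3-methoxy-4-(pivaloyloxy)phenyl]propanoyl}oxazolidin-2-one F2, which carries the same threo relationship and absolute sense as lactone 11. LiAlH4 in THF at 0 °C then cleaves the imide reductively to the C9 carbinol and removes both pivalates, which gives 12.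

Step 7. If the ring A pivalate is cleaved before the lactone has been opened, the para-phenoxide can expel the lactone carboxylate through a quinone methide. That would cost the C7 oxygen or its configuration; an acidic work-up could do the same to the p-hydroxybenzylic alcohol. The fallback separates the two events; it sets out from lactone 11 and comes back at target 12. LiBH4 in THF at −20 → 0 °C should reduce only the strained lactone and give 4-{(1S,2S)-2-[2,6-dimethoxy-4-(pivaloyloxy)phenoxy]-1,3-dihydroxypropyl}-2-methoxyphenyl pivalate F3 with both aryl esters in place. The pivalates are then removed from F3 with LiAlH4 in THF at 0 °C, at a stage where no benzylic leaving group remains, and neutral work-up gives 12.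

Step 2. The acylation may discriminate too little between the two hydroxyls or run on to the bis-ester, and the hydroquinone may re-oxidize before it is acylated. The fallback fixes the oxygen pattern by the choice of starting material; it sets out from benzyl bromoacetate 6 and comes back at ester 7.
- Commercial syringaldehyde F4, whose only phenol is the flanked one, is alkylated with 6 (K2CO3, acetone, reflux) to benzyl 2-(4-formyl-2,6-dimethoxyphenoxy)acetate F5.
- Baeyer–Villiger oxidation of the electron-rich aryl aldehyde (mCPBA, CH2Cl2) gives benzyl 2-[4-(formyloxy)-2,6-dimethoxyphenoxy]acetate F6.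
- Brief methanolysis of the formate (Et3N, MeOH, 0 °C) gives benzyl 2-(4-hydroxy-2,6-dimethoxyphenoxy)acetate F7.
- Pivaloylation (PivCl, pyridine) gives 7.

Further compounds
F1 | step 6 | (R)-4-benzyl-3-{2-[2,6-dimethoxy-4-(pivaloyloxy)phenoxy]acetyl}oxazolidin-2-one | COc1cc(OC(=O)C(C)(C)C)cc(OC)c1OCC(=O)N1C(=O)OC[C@H]1Cc1ccccc1
F2 | step 6 | (R)-4-benzyl-3-{(2R,3S)-2-[2,6-dimethoxy-4-(pivaloyloxy)phenoxy]-3-hydroxy-3-[3-methoxy-4-(pivaloyloxy)phenyl]propanoyl}oxazolidin-2-one | COc1cc([C@H](O)[C@H](C(=O)N2C(=O)OC[C@H]2Cc2ccccc2)Oc2c(OC)cc(OC(=O)C(C)(C)C)cc2OC)ccc1OC(=O)C(C)(C)C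
F3 | step 7 | 4-{(1S,2S)-2-[2,6-dimethoxy-4-(pivaloyloxy)phenoxy]-1,3-dihydroxypropyl}-2-methoxyphenyl pivalate | COc1cc([C@H](O)[C@H](CO)Oc2c(OC)cc(OC(=O)C(C)(C)C)cc2OC)ccc1OC(=O)C(C)(C)C
F4 | step 2 | syringaldehyde (4-hydroxy-3,5-dimethoxybenzaldehyde) | COc1cc(C=O)cc(OC)c1O
F5 | step 2 | benzyl 2-(4-formyl-2,6-dimethoxyphenoxy)acetate | COc1cc(C=O)cc(OC)c1OCC(=O)OCc1ccccc1
F6 | step 2 | benzyl 2-[4-(formyloxy)-2,6-dimethoxyphenoxy]acetate | COc1cc(OC=O)cc(OC)c1OCC(=O)OCc1ccccc1
F7 | step 2 | benzyl 2-(4-hydroxy-2,6-dimethoxyphenoxy)acetate | COc1cc(O)cc(OC)c1OCC(=O)OCc1ccccc1
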